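## Retrosynthetic overview

1. Feature: the cycloheptene carries oxygen at C8 and at C1 on either side of the C9=C10(CH3) alkene and is fused to the cyclopentane through quaternary C3 and C7. This is the imprint of a 3-oxidopyrylium (C7–C8–C9–C10–C1 plus ring oxygen) added across a tethered C3(CH3)=C2H2 alkene.
2. Late disconnections: C8 O-aroyl (ester), C8–H (directed ketone reduction), C1 O-acetyl and C7–H (reductive opening of the C7–O bridge bond) lead back to the oxygen-bridged tricycle 15.
3. Key disconnection: 15 ⇒ acetoxypyranone 13; C7–C3 and C1–C2 form together, closing the cyclopentane and the seven-membered carbocycle in one step.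
4. 13 ⇒ furyl diol 11 (oxidative furan-to-pyranone ring expansion) ⇒ furyl ketone 10 ⇒ 3-methylfuran + dioxolanone 6; C6 comes from (R)-2-hydroxy-3-methylbutanoic acid by retentive α-alkylation.
5. Ring order: pyranone (from the furan) first, then cyclopentane and cycloheptene simultaneously; no ring is formed after the key step.

Key step: step 8

Remark (numbering): locants C1–C10 are those of the carbocyclic skeleton, not IUPAC locants. C1 = CH–OAc, C2 = CH2, C3 = ring-fusion C(CH3), C4 and C5 = cyclopentane CH2, C6 = C(OH)(isopropyl), C7 = ring-fusion CH, C8 = CH–O-aroyl, C9 = olefinic CH, C10 = olefinic C–CH3. β is the face of C7–H, C1–O and C8–O in the target; α is the face of C3–CH3 and C6–OH.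

Remark (assumption): the centres that become C7 and C1 are both made planar in step 8, so 11–13 are carried as mixtures at these centres and their SMILES leave them open. Acid 20 is taken as a catalogue compound.

## Route

Step 1
Reactants: 1 (R)-2-hydroxy-3-methylbutanoic acid
Product: 2 (2R,5R)-2-tert-butyl-5-(propan-2-yl)-1,3-dioxolan-4-one (cis)
Conditions: pivalaldehyde, p-toluenesulfonic acid (cat.), H2SO4 (cat.), pentane, reflux, Dean–Stark; cis isomer purified
Reagents that add atoms: pivalaldehyde (2,2-dimethylpropanal), CC(C)(C)C=O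
Why: acid-catalysed acetalisation with azeotropic removal of water should place tert-butyl and isopropyl cis under thermodynamic control, so the new (2R) acetal centre stores the configuration of C5, the later C6 of the target.

Step 2
Reactants: 3 4-bromo-2-methylbut-1-ene
Product: 4 4-iodo-2-methylbut-1-ene
Conditions: NaI, acetone, reflux
Reagents that add atoms: sodium iodide, [Na+].[I-]
Why: Finkelstein halide exchange, driven by precipitation of NaBr, should give the more reactive primary iodide for the hindered enolate alkylation; no stereocentre is involved.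

Step 3
Reactants: 2 (2R,5R)-2-tert-butyl-5-(propan-2-yl)-1,3-dioxolan-4-one; 4 4-iodo-2-methylbut-1-ene
Product: 6 (2R,5R)-2-tert-butyl-5-(3-methylbut-3-en-1-yl)-5-(propan-2-yl)-1,3-dioxolan-4-one, via lithium enolate 5 (not isolated)
Conditions: LiN(iPr)2, THF, −78 °C; then 4, DMPU, −78 → −30 °C
Reagents that add atoms: none
Why: enolate alkylation by self-regeneration of the stereocentre: C5 is trigonal in 5, the (2R) acetal centre keeps the chirality, and the iodide should enter anti to tert-butyl, so the chain takes the place of the former C5–H with overall retention and sets C6 of the target as R.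

Step 4
Reactants: 7 3-methylfuran; 6 (2R,5R)-2-tert-butyl-5-(3-methylbut-3-en-1-yl)-5-(propan-2-yl)-1,3-dioxolan-4-one
Product: 10 (2R)-2-hydroxy-5-methyl-1-(4-methylfuran-2-yl)-2-(propan-2-yl)hex-5-en-1-one, via 4-methyl-2-furyllithium 8 (not isolated), via lithium hemiketal alkoxide 9 (not isolated)
Conditions: 7 (1.5 equiv), t-BuLi (1.4 equiv), THF, −78 → −30 °C; then 6, −78 °C; AcOH, −78 °C → rt
Reagents that add atoms: none
Why: α-lithiation of the furan at the position remote from the methyl group (favoured with the bulky base) and single addition of 8 to the lactone carbonyl (acyl substitution) should give 9, which persists at −78 °C and collapses only after protonation with loss of pivalaldehyde, so no second addition occurs, C6 is untouched, and any 3-methyl-2-furyl isomer is removed by chromatography.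

Step 5
Reactants: 10 (2R)-2-hydroxy-5-methyl-1-(4-methylfuran-2-yl)-2-(propan-2-yl)hex-5-en-1-one
Product: 11 (2R)-5-methyl-1-(4-methylfuran-2-yl)-2-(propan-2-yl)hex-5-ene-1,2-diol (both C1 epimers)
Conditions: NaBH4, MeOH, 0 °C
Reagents that add atoms: none
Why: borohydride reduction of the furyl ketone should give the furfuryl alcohol needed for ring expansion; the new carbinol centre (later C7) forms without control and is destroyed in step 8.

Step 6
Reactants: 11 (2R)-5-methyl-1-(4-methylfuran-2-yl)-2-(propan-2-yl)hex-5-ene-1,2-diol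
Product: 12 6-hydroxy-2-[(3R)-3-hydroxy-2,6-dimethylhept-6-en-3-yl]-5-methyl-2H-pyran-3(6H)-one (mixture at both pyranone stereocentres)
Conditions: NBS (1.05 equiv), NaHCO3, THF/H2O (4:1), 0 °C
Reagents that add atoms: water, O
Why: Achmatowicz rearrangement: NBS should oxidise the electron-rich furan at its free α-position much faster than it attacks the 1,1-disubstituted alkene, the carbinol oxygen becomes the pyranone ring oxygen, the furan methyl ends on pyranone C5 (= C10), and the bicarbonate buffer keeps the tertiary hydroxyl from forming a bicyclic ketal under acid.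

Step 7
Reactants: 12 6-hydroxy-2-[(3R)-3-hydroxy-2,6-dimethylhept-6-en-3-yl]-5-methyl-2H-pyran-3(6H)-one
Product: 13 6-acetoxy-2-[(3R)-3-hydroxy-2,6-dimethylhept-6-en-3-yl]-5-methyl-2H-pyran-3(6H)-one (mixture at both pyranone stereocentres)
Conditions: Ac2O (1.2 equiv), pyridine, 4-(dimethylamino)pyridine (cat.), CH2Cl2, 0 °C
Reagents that add atoms: acetic anhydride, CC(=O)OC(C)=O
Why: O-acylation of the hemiacetal hydroxyl, which is far more reactive than the hindered tertiary alcohol, should install the leaving group for ylide formation; both pyranone stereocentres are lost in the next step.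

Step 8
Reactants: 13 6-acetoxy-2-[(3R)-3-hydroxy-2,6-dimethylhept-6-en-3-yl]-5-methyl-2H-pyran-3(6H)-one
Product: 15 (1S,3R,6R,7S)-1,7-epoxy-6-hydroxy-3,10-dimethyl-6-(propan-2-yl)bicyclo[5.3.0]dec-9-en-8-one (locants of the remark; oxygen bridge β, C3–CH3 α), via 3-oxidopyrylium ylide 14 (not isolated)
Conditions: DBU (1.5 equiv), MeCN (0.01 M), rt → 60 °C
Reagents that add atoms: none
Why: DBU removes the C7 proton α to the C8 ketone and acetate leaves from C1, giving the planar 3-oxidopyrylium 14, whose C7 and C1 termini add suprafacially across the tethered C3=C2 alkene in a concerted intramolecular dipolar (5+2) cycloaddition; the closest known reaction is the oxidopyrylium–alkene cycloaddition of acetoxypyranones carrying a three-atom tether. The cyclopentane closes by C7–C3 bond formation in the exo mode (C6–C5–C4 link the ylide terminus to the internal alkene carbon, C2 stays outside the ring), and C1–C2 bond formation completes the seven-membered carbocycle at the same time as an 8-oxabicyclo[3.2.1]oct-3-en-2-one. C7 and C1 are set together because both bonds form on one face of the ylide, so the oxygen bridge is cis at both; C3 is set by the tether, which can only span the bridgehead and the exo position of the two-carbon bridge, so C4 is syn and CH3 is endo, anti to the bridge oxygen. The step needs facial selectivity relative to C6, and C6 should secure it: with the tether perpendicular to the ylide plane, the position eclipsing C7–C8 next to the oxido oxygen is taken by the hydroxyl (hydrogen bond to O–, no A(1,3) strain) and the isopropyl group turns toward the unsubstituted ring oxygen, which puts the alkene on the face leading to 15. Regiochemistry is fixed by the tether, since the bridged alternative cannot be reached, and high dilution together with the Thorpe–Ingold effect of quaternary C6 should keep ring closure ahead of ylide dimerisation.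

Step 9
Reactants: 15 (1S,3R,6R,7S)-1,7-epoxy-6-hydroxy-3,10-dimethyl-6-(propan-2-yl)bicyclo[5.3.0]dec-9-en-8-one
Product: 17 (1S,3R,6R,7R)-1,6-dihydroxy-3,10-dimethyl-6-(propan-2-yl)bicyclo[5.3.0]dec-9-en-8-one (trans-fused, C7–H β), via samarium dienolate 16 (not isolated)
Conditions: SmI2 (2.2 equiv), THF/MeOH (10:1), −78 °C
Reagents that add atoms: none
Why: reduction of an α-alkoxy ketone by SmI2: two single-electron transfers should break the C7–O bond next to the ketyl carbon and leave the oxygen on C1, 16 should be protonated at C7 from the β face where the just-released samarium-bound C1 alkoxide holds the proton donor, and the trans-fused ketone is also the expected thermodynamic epimer (C8 cis to OH and CH3 instead of isopropyl, with a C6–OH···O=C8 hydrogen bond), so C7 can be equilibrated through the enol if needed.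

Step 10
Reactants: 17 (1S,3R,6R,7R)-1,6-dihydroxy-3,10-dimethyl-6-(propan-2-yl)bicyclo[5.3.0]dec-9-en-8-one
Product: 18 (1S,3R,6R,7R)-1-acetoxy-6-hydroxy-3,10-dimethyl-6-(propan-2-yl)bicyclo[5.3.0]dec-9-en-8-one
Conditions: Ac2O, pyridine, 4-(dimethylamino)pyridine (cat.), CH2Cl2, 0 °C → rt
Reagents that add atoms: acetic anhydride, CC(=O)OC(C)=O
Why: nucleophile-catalysed acetylation should take the only secondary hydroxyl (C1) while the tertiary C6 hydroxyl stays free; no stereocentre is touched under these mildly basic conditions.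

Step 11
Reactants: 18 (1S,3R,6R,7R)-1-acetoxy-6-hydroxy-3,10-dimethyl-6-(propan-2-yl)bicyclo[5.3.0]dec-9-en-8-one
Product: 19 (1S,3R,6R,7S,8S)-1-acetoxy-3,10-dimethyl-6-(propan-2-yl)bicyclo[5.3.0]dec-9-ene-6,8-diol (8β-OH)
Conditions: Me4NBH(OAc)3, MeCN/AcOH (1:1), −20 → 0 °C
Reagents that add atoms: none
Why: hydroxyl-directed 1,2-reduction (Evans–Saksena): exchange of an acetate on boron for the C6 hydroxyl, which lies on the α face beside the carbonyl plane, should deliver hydride intramolecularly to the α face of C8 and give the 8β-alcohol (8S, anti to C6–OH), while the free reagent reduces neither the enone nor the acetate.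

Step 12
Reactants: 19 (1S,3R,6R,7S,8S)-1-acetoxy-3,10-dimethyl-6-(propan-2-yl)bicyclo[5.3.0]dec-9-ene-6,8-diol; 20 4-[(tert-butyldimethylsilyl)oxy]benzoic acid
Product: 21 (1S,3R,6R,7S,8S)-1-acetoxy-6-hydroxy-3,10-dimethyl-6-(propan-2-yl)bicyclo[5.3.0]dec-9-en-8-yl 4-[(tert-butyldimethylsilyl)oxy]benzoate
Conditions: DCC, 4-(dimethylamino)pyridine, CH2Cl2, rt
Reagents that add atoms: none
Why: Steglich esterification should acylate the secondary allylic C8 hydroxyl through the acylpyridinium ion; the tertiary C6 hydroxyl does not react, and C8 keeps its configuration because its C–O bond is not broken.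

Step 13
Reactants: 21 (1S,3R,6R,7S,8S)-1-acetoxy-6-hydroxy-3,10-dimethyl-6-(propan-2-yl)bicyclo[5.3.0]dec-9-en-8-yl 4-[(tert-butyldimethylsilyl)oxy]benzoate
Product: 22 (3R,3aS,4S,7S,8aR)-7-acetoxy-3-hydroxy-6,8a-dimethyl-3-(propan-2-yl)-1,2,3,3a,4,7,8,8a-octahydroazulen-4-yl 4-hydroxybenzoate (target; 1S,3R,6R,7S,8S in the locants of the remark)
Conditions: Bu4NF, AcOH, THF, 0 °C
Reagents that add atoms: none
Why: fluoride cleavage of the aryl silyl ether, buffered with acetic acid so that the phenoxide cannot cause acyl migration or ester cleavage, should leave the acetate, the benzoate ester and all five stereocentres untouched.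

## Compound list

1 | (R)-2-hydroxy-3-methylbutanoic acid | CC(C)[C@@H](O)C(=O)O | starting material
2 | (2R,5R)-2-tert-butyl-5-(propan-2-yl)-1,3-dioxolan-4-one (cis) | CC(C)[C@H]1O[C@@H](C(C)(C)C)OC1=O | intermediate
3 | 4-bromo-2-methylbut-1-ene | C=C(C)CCBr | starting material
4 | 4-iodo-2-methylbut-1-ene | C=C(C)CCI | intermediate
5 | lithium enolate of 2, lithium (2R)-2-tert-butyl-5-(propan-2-yl)-1,3-dioxol-4-olate | CC(C)C1=C(O[Li])O[C@H](C(C)(C)C)O1 | intermediate (not isolated)
6 | (2R,5R)-2-tert-butyl-5-(3-methylbut-3-en-1-yl)-5-(propan-2-yl)-1,3-dioxolan-4-one | CC(C)[C@@]1(CCC(C)=C)O[C@@H](C(C)(C)C)OC1=O | intermediate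
7 | 3-methylfuran | Cc1ccoc1 | starting material
8 | 4-methyl-2-furyllithium | Cc1coc([Li])c1 | intermediate (not isolated)
9 | lithium hemiketal alkoxide, lithium (2R,5R)-2-tert-butyl-5-(3-methylbut-3-en-1-yl)-4-(4-methylfuran-2-yl)-5-(propan-2-yl)-1,3-dioxolan-4-olate (C4 unassigned) | CC(C)[C@@]1(CCC(C)=C)O[C@@H](C(C)(C)C)OC1(O[Li])c1cc(C)co1 | intermediate (not isolated)
10 | (2R)-2-hydroxy-5-methyl-1-(4-methylfuran-2-yl)-2-(propan-2-yl)hex-5-en-1-one | CC(C)[C@](O)(CCC(C)=C)C(=O)c1cc(C)co1 | intermediate
11 | (2R)-5-methyl-1-(4-methylfuran-2-yl)-2-(propan-2-yl)hex-5-ene-1,2-diol (both C1 epimers) | CC(C)[C@](O)(CCC(C)=C)C(O)c1cc(C)co1 | intermediate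
12 | 6-hydroxy-2-[(3R)-3-hydroxy-2,6-dimethylhept-6-en-3-yl]-5-methyl-2H-pyran-3(6H)-one (mixture at pyranone C2 and C6) | CC(C)[C@](O)(CCC(C)=C)C1OC(O)C(C)=CC1=O | intermediate
13 | 6-acetoxy-2-[(3R)-3-hydroxy-2,6-dimethylhept-6-en-3-yl]-5-methyl-2H-pyran-3(6H)-one (mixture at pyranone C2 and C6) | CC(=O)OC1OC([C@](O)(C(C)C)CCC(C)=C)C(=O)C=C1C | intermediate
14 | 3-oxidopyrylium ylide, 2-[(3R)-3-hydroxy-2,6-dimethylhept-6-en-3-yl]-5-methylpyrylium-3-olate | CC(C)[C@](O)(CCC(C)=C)c1[o+]cc(C)cc1[O-] | intermediate (not isolated)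
15 | (1S,3R,6R,7S)-1,7-epoxy-6-hydroxy-3,10-dimethyl-6-(propan-2-yl)bicyclo[5.3.0]dec-9-en-8-one (oxygen-bridged hydroazulenone; locants of the remark) | O3[C@H]1C[C@@]2(C)CC[C@@](O)(C(C)C)[C@]23C(=O)C=C1C | intermediate
16 | samarium dienolate, C7=C8 enolate and C1 alkoxide of 17 bound to SmI2 units of trivalent samarium | I[Sm](I)O[C@H]1C[C@@]2(C)CC[C@@](O)(C(C)C)C2=C(O[Sm](I)I)C=C1C | intermediate (not isolated)
17 | (1S,3R,6R,7R)-1,6-dihydroxy-3,10-dimethyl-6-(propan-2-yl)bicyclo[5.3.0]dec-9-en-8-one (trans-fused) | O[C@H]1C[C@@]2(C)CC[C@@](O)(C(C)C)[C@@H]2C(=O)C=C1C | intermediate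
18 | (1S,3R,6R,7R)-1-acetoxy-6-hydroxy-3,10-dimethyl-6-(propan-2-yl)bicyclo[5.3.0]dec-9-en-8-one | CC(=O)O[C@H]1C[C@@]2(C)CC[C@@](O)(C(C)C)[C@@H]2C(=O)C=C1C | intermediate
19 | (1S,3R,6R,7S,8S)-1-acetoxy-3,10-dimethyl-6-(propan-2-yl)bicyclo[5.3.0]dec-9-ene-6,8-diol | CC(=O)O[C@H]1C[C@@]2(C)CC[C@@](O)(C(C)C)[C@@H]2[C@@H](O)C=C1C | intermediate
20 | 4-[(tert-butyldimethylsilyl)oxy]benzoic acid | CC(C)(C)[Si](C)(C)Oc1ccc(cc1)C(=O)O | starting material
21 | (1S,3R,6R,7S,8S)-1-acetoxy-6-hydroxy-3,10-dimethyl-6-(propan-2-yl)bicyclo[5.3.0]dec-9-en-8-yl 4-[(tert-butyldimethylsilyl)oxy]benzoate | CC(=O)O[C@H]1C[C@@]2(C)CC[C@@](O)(C(C)C)[C@@H]2[C@@H](OC(=O)c2ccc(O[Si](C)(C)C(C)(C)C)cc2)C=C1C | intermediate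
22 | (3R,3aS,4S,7S,8aR)-7-acetoxy-3-hydroxy-6,8a-dimethyl-3-(propan-2-yl)-1,2,3,3a,4,7,8,8a-octahydroazulen-4-yl 4-hydroxybenzoate | CC(=O)O[C@H]1C[C@@]2(C)CC[C@@](O)(C(C)C)[C@@H]2[C@@H](OC(=O)c2ccc(O)cc2)C=C1C | target

## Step count and risks

Total: 13 steps. Longest linear sequence: 12 steps (1 → 2 → 6 → 10 → 11 → 12 → 13 → 15 → 17 → 18 → 19 → 21 → 22; step 2 is a side branch).

Steps most likely to fail:

**Step 9 (opening of the oxygen bridge).** The same bridging oxygen is α to the ketone at C7 and vinylogously γ to it at C1, so electron transfer to the enone may expel it from C1 instead of C7. The product enone may also be reduced further, or the enolate may be protonated at C7 from the α face. The fallback sets out from 15 and comes back at 18. Hydrogenation of 15 (H2, palladium on carbon (Pd/C), EtOAc) from the exo face should give the 9,10-dihydro cycloadduct F4 (C10–CH3 α), whose saturated ketone has only one reducible C–O bond. SmI2 in THF/MeOH at −78 °C should then give, through the saturated samarium enolate F5, the saturated hydroxy ketone F6. Acetylation of the C1 hydroxyl (Ac2O, pyridine) gives the saturated acetoxy ketone F7. IBX in DMSO at 70 °C (or a Saegusa–Ito sequence) dehydrogenates F7 to 18; this is the only possible direction because C3 and C6, the carbons next to C7, carry no hydrogen.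

**Step 8 (key cycloaddition).** The free C6 hydroxyl is β to the C8 ketone, so under DBU the acetoxypyranone may fragment by retro-aldol cleavage of C6–C7, or the ylide may dimerise before the congested C7–C3 bond forms. Hydrogen-bond control of the face may also prove weaker than expected. The fallback sets out from 13 and comes back at 15. N-(Trimethylsilyl)imidazole in MeCN at rt should silylate the tertiary hydroxyl and give the C6 O-trimethylsilyl acetoxypyranone F1, which can no longer undergo retro-aldol cleavage. DBU at 60 °C should convert it through the silylated 3-oxidopyrylium ylide F2 into the C6 O-trimethylsilyl cycloadduct F3. Here the face is selected by sterics alone, the slim O–Si oxygen rather than the branched isopropyl carbon lying next to the oxido. Citric acid in MeOH removes the silyl group and returns 15.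

**Step 11 (directed reduction of the C8 ketone).** The hindered tertiary C6 hydroxyl may exchange onto boron too slowly, leaving the ketone untouched, or hydride may arrive undirected from the β face, away from the pseudoaxial C3 methyl, and set the wrong C8 configuration. The fallback sets out from 18 and comes back at 21. Luche reduction (NaBH4, CeCl3·7H2O, MeOH, −78 °C) is expected to attack from the open β face and give the C8-epimeric 8α-alcohol F8. Mitsunobu esterification of F8 with acid 20 (PPh3, DIAD, toluene, 0 °C → rt) inverts C8 and forms 21 directly, so step 12 is skipped.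

Further compounds
F1 | step 8 | 6-acetoxy-5-methyl-2-[(3R)-2,6-dimethyl-3-(trimethylsilyloxy)hept-6-en-3-yl]-2H-pyran-3(6H)-one | CC(=O)OC1OC([C@](O[Si](C)(C)C)(C(C)C)CCC(C)=C)C(=O)C=C1C
F2 | step 8 | 5-methyl-2-[(3R)-2,6-dimethyl-3-(trimethylsilyloxy)hept-6-en-3-yl]pyrylium-3-olate (not isolated) | CC(C)[C@](O[Si](C)(C)C)(CCC(C)=C)c1[o+]cc(C)cc1[O-]
F3 | step 8 | C6 O-trimethylsilyl ether of 15 | O3[C@H]1C[C@@]2(C)CC[C@@](O[Si](C)(C)C)(C(C)C)[C@]23C(=O)C=C1C
F4 | step 9 | 9,10-dihydro derivative of 15 (C10–CH3 α) | O3[C@H]1C[C@@]2(C)CC[C@@](O)(C(C)C)[C@]23C(=O)C[C@@H]1C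
F5 | step 9 | samarium enolate of F6, C7=C8 enolate and C1 alkoxide bound to SmI2 units of trivalent samarium (not isolated) | I[Sm](I)O[C@H]1C[C@@]2(C)CC[C@@](O)(C(C)C)C2=C(O[Sm](I)I)C[C@@H]1C
F6 | step 9 | 9,10-dihydro derivative of 17 (trans-fused, C10–CH3 α) | O[C@H]1C[C@@]2(C)CC[C@@](O)(C(C)C)[C@@H]2C(=O)C[C@@H]1C
F7 | step 9 | 9,10-dihydro derivative of 18 (C10–CH3 α) | CC(=O)O[C@H]1C[C@@]2(C)CC[C@@](O)(C(C)C)[C@@H]2C(=O)C[C@@H]1C
F8 | step 11 | C8 epimer of 19 (8α-OH) | CC(=O)O[C@H]1C[C@@]2(C)CC[C@@](O)(C(C)C)[C@@H]2[C@H](O)C=C1C
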